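**Strategy.** The route rests on cutting the C3a–C7a bond of the 3-alkoxycyclohexa-2,4-dienone ring (C3a, C4, C5, C6, C7, C7a). That ring is read as the product of a vinylketene–alkoxyalkyne annulation: O1–C7a=C7 is a former ynol ether, C6 a ketene carbon, and C3a–C4=C5 its vinyl arm. Photolysis of an acyclic α-diazo-β′-methoxy enone carrying a tethered ethynyl ether should trigger Wolff rearrangement, intramolecular [2+2] (C3a–C7a, closing the dihydrofuran), 4π opening and 6π closure onto the fully substituted C5, which blocks aromatisation and gives the target directly. The C2/C3 pair comes from a catalytic anti-crotylation.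

Key step: step 10

Remark: atom labels (O1, C2, C3, C3a, C4 to C7, C7a) are those of the 2,3-dihydrobenzofuran skeleton of the target and are used for the corresponding atoms of all precursors.
Assumption: (R)-SEGPHOS is taken as the ligand enantiomer that delivers (1R,2R)-3; if the sense is the opposite, the other enantiomer is used.

Step 1
Reactants: 1 3,4-dimethoxybenzyl alcohol; 2 but-3-en-2-yl acetate (racemic)
Product: 3 (1R,2R)-1-(3,4-dimethoxyphenyl)-2-methylbut-3-en-1-ol
Conditions: [Ir(cod)Cl]2 (2.5 mol%), (R)-SEGPHOS (5 mol%), 4-cyano-3-nitrobenzoic acid (10 mol%), Cs2CO3 (20 mol%), THF, 90 °C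
Reagents that add atoms: none
Why: Iridium-catalysed transfer-hydrogenative carbonyl crotylation from the alcohol oxidation level: 1 is dehydrogenated to the aldehyde, which is attacked by the (E)-σ-crotyliridium species through a closed chair transition state, so the anti relationship follows from the (E)-crotyl geometry and the absolute configuration at C1 and C2 from the chiral SEGPHOS–iridium C,O-benzoate catalyst.

Step 2
Reactants: 3 (1R,2R)-1-(3,4-dimethoxyphenyl)-2-methylbut-3-en-1-ol
Product: 6 triisopropyl[({(1R,2R)-1-(3,4-dimethoxyphenyl)-2-methylbut-3-en-1-yl}oxy)ethynyl]silane, via dichlorovinyl ether 4 (not isolated), via lithium alkoxyacetylide 5 (not isolated)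
Conditions: KH, THF, 0 °C; Cl2C=CHCl, −50 °C to rt; n-BuLi (2.4 equiv), −78 to −40 °C; i-Pr3SiOTf, −78 to 0 °C
Reagents that add atoms: trichloroethylene ClC=C(Cl)Cl; triisopropylsilyl trifluoromethanesulfonate CC(C)[Si](OS(=O)(=O)C(F)(F)F)(C(C)C)C(C)C
Why: Ynol ether synthesis by the alkoxide–trichloroethylene route: the potassium alkoxide adds to dichloroacetylene formed in situ to give (E)-dichlorovinyl ether 4, n-BuLi effects elimination and Cl–Li exchange to alkoxyacetylide 5, and C-silylation gives 6 with the benzylic C–O bond, and hence both stereocentres, untouched.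

Step 3
Reactants: 6 triisopropyl[({(1R,2R)-1-(3,4-dimethoxyphenyl)-2-methylbut-3-en-1-yl}oxy)ethynyl]silane
Product: 8 (3R,4R)-4-(3,4-dimethoxyphenyl)-3-methyl-4-{[(triisopropylsilyl)ethynyl]oxy}butan-1-ol, via alkyl-9-BBN adduct 7 (not isolated)
Conditions: 9-BBN, THF, 0 °C to rt; then NaOH, H2O2, 0 °C
Reagents that add atoms: hydrogen peroxide OO
Why: Hydroboration–oxidation: 9-BBN should add anti-Markovnikov to the monosubstituted alkene much faster than to the internal, silyl-shielded alkynyl ether, and oxidation with retention gives the primary alcohol without touching C3 or C4.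

Step 4
Reactants: 8 (3R,4R)-4-(3,4-dimethoxyphenyl)-3-methyl-4-{[(triisopropylsilyl)ethynyl]oxy}butan-1-ol
Product: 9 (3R,4R)-4-(3,4-dimethoxyphenyl)-3-methyl-4-{[(triisopropylsilyl)ethynyl]oxy}butanal
Conditions: SO3·pyridine, DMSO, i-Pr2NEt, CH2Cl2, 0 °C
Reagents that add atoms: none
Why: Parikh–Doering oxidation, an amine-buffered activated-DMSO method that stops at the aldehyde and spares the acid-labile ynol ether; C3 is β to the new carbonyl and cannot epimerise.

Step 5
Reactants: 9 (3R,4R)-4-(3,4-dimethoxyphenyl)-3-methyl-4-{[(triisopropylsilyl)ethynyl]oxy}butanal; 10 pent-1-en-4-yne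
Product: 12 (8R,9R)-9-(3,4-dimethoxyphenyl)-8-methyl-9-{[(triisopropylsilyl)ethynyl]oxy}non-1-en-4-yn-6-ol (both C6 epimers), via lithium pent-4-en-1-ynide 11 (not isolated)
Conditions: 10, n-BuLi, THF, −78 °C; then 9, −78 °C; aq NH4Cl
Reagents that add atoms: none
Why: 1,2-Addition of a lithium acetylide to an aldehyde: deprotonation of 10 at −78 °C should take only the sp C–H, the C-silyl group keeps the ynol ether out of acetylide exchange, and the new carbinol centre (formed as a mixture) is removed in step 6.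

Step 6
Reactants: 12 (8R,9R)-9-(3,4-dimethoxyphenyl)-8-methyl-9-{[(triisopropylsilyl)ethynyl]oxy}non-1-en-4-yn-6-ol
Product: 13 (8R,9R)-9-(3,4-dimethoxyphenyl)-8-methyl-9-{[(triisopropylsilyl)ethynyl]oxy}non-1-en-4-yn-6-one
Conditions: MnO2 (activated), CH2Cl2, rt
Reagents that add atoms: none
Why: Neutral MnO2 oxidation of a propargylic alcohol, which erases the uncontrolled carbinol centre of 12 without base that could isomerise the skipped enyne.

Step 7
Reactants: 13 (8R,9R)-9-(3,4-dimethoxyphenyl)-8-methyl-9-{[(triisopropylsilyl)ethynyl]oxy}non-1-en-4-yn-6-one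
Product: 14 (4E,8R,9R)-9-(3,4-dimethoxyphenyl)-4-methoxy-8-methyl-9-{[(triisopropylsilyl)ethynyl]oxy}nona-1,4-dien-6-one
Conditions: K2CO3 (10 mol%), MeOH, 0 °C
Reagents that add atoms: methanol CO
Why: Base-catalysed oxa-Michael addition of methanol to the ynone: reversible addition–elimination should funnel the product to the (E)-β-methoxy enone (OMe trans to the acyl group), and catalytic base at 0 °C limits migration of the skipped alkene.

Step 8
Reactants: 14 (4E,8R,9R)-9-(3,4-dimethoxyphenyl)-4-methoxy-8-methyl-9-{[(triisopropylsilyl)ethynyl]oxy}nona-1,4-dien-6-one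
Product: 16 (4E,8R,9R)-7-diazo-9-(3,4-dimethoxyphenyl)-4-methoxy-8-methyl-9-{[(triisopropylsilyl)ethynyl]oxy}nona-1,4-dien-6-one, via trifluoroacetyl diketone 15 (not isolated)
Conditions: LiN(SiMe3)2, THF, −78 °C; CF3CO2CH2CF3; then MsN3, Et3N, H2O, MeCN, rt
Reagents that add atoms: methanesulfonyl azide CS(=O)(=O)N=[N+]=[N-]
Why: Detrifluoroacetylative diazo transfer: LiN(SiMe3)2 should remove the α′ proton of the vinylogous ester under kinetic control (the site selectivity of Stork–Danheiser alkylations), Claisen trifluoroacetylation gives 15, and Regitz-type transfer from MsN3 with loss of the activating group places the diazo group on C3a next to the untouched C3 stereocentre.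

Step 9
Reactants: 16 (4E,8R,9R)-7-diazo-9-(3,4-dimethoxyphenyl)-4-methoxy-8-methyl-9-{[(triisopropylsilyl)ethynyl]oxy}nona-1,4-dien-6-one
Product: 17 (4E,8R,9R)-7-diazo-9-(3,4-dimethoxyphenyl)-9-(ethynyloxy)-4-methoxy-8-methylnona-1,4-dien-6-one
Conditions: Bu4NF, wet THF, −20 to 0 °C; cold filtration through neutral alumina, used at once
Reagents that add atoms: none
Why: Fluoride-induced C(sp)–Si cleavage unmasks the terminal ynol ether only at the last moment, because 17 is prone to intramolecular dipolar cycloaddition and to sigmatropic loss of the benzylic ynol ether on warming.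

Step 10
Reactants: 17 (4E,8R,9R)-7-diazo-9-(3,4-dimethoxyphenyl)-9-(ethynyloxy)-4-methoxy-8-methylnona-1,4-dien-6-one
Product: 21 (2R,3R,5S)-2-(3,4-dimethoxyphenyl)-5-methoxy-3-methyl-5-(prop-2-en-1-yl)-2,3-dihydro-1-benzofuran-6(5H)-one, via vinylketene 18 (not isolated), via bicyclic cyclobutenone 19 (not isolated), via dienylketene 20 (not isolated)
Conditions: hν (300 nm, Pyrex), degassed dry CH2Cl2 (0.005 M), 0 °C to rt; then 50 °C in the dark if 19 persists; chromatography
Reagents that add atoms: none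
Why: Proposed new method: irradiation should expel N2 from 17 with concerted Wolff migration of the β-methoxyvinyl group (alkene geometry retained) to give vinylketene 18, whose C6=C3a bond undergoes an intramolecular [2+2] cycloaddition with the tethered ynol ether (C7 to C6, C7a to C3a); conrotatory 4π opening of the resulting 4-vinylcyclobutenone 19 gives dienylketene 20, and disrotatory 6π electrocyclisation (C6 to C5) gives 21. The closest known reaction type is the Danheiser benzannulation in its photochemical diazo ketone form, run between two molecules with alkoxyalkynes and ending in a phenol, together with the thermal reclosure of dienylketenes to 6,6-disubstituted cyclohexa-2,4-dienones; new here are the oxygen tether and the stop at the dienone, enforced by the fully substituted C5. The dihydrofuran ring closes in the [2+2] event by formation of C3a–C7a across the three-atom C3–C2–O1 tether (exo with respect to the alkyne), and the six-membered ring closes in the 6π step, for which the cis arrangement of C7 and C4 on the C7a=C3a bond is fixed by the new ring. The step needs the ynol ether terminus C7 to bond to the ketene carbon C6, which the oxygen polarisation of the alkyne and the tether both dictate, and it needs ketene capture by the ynol ether to outrun addition of the allyl alkene and 1,2-hydrogen shift from C3, which the high ketenophilicity of alkynyl ethers and the carbene-free photochemical Wolff pathway should secure. C2 and C3 are not touched; C5 is the only new stereocentre and is set by the helical sense of the 6π closure, for which the remote C3 methyl group is the only control element, so no more than a modest preference is expected and the (5S) isomer 21 is separated from its C5 epimer by chromatography.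

**Compound list**

1 | 3,4-dimethoxybenzyl alcohol | COc1ccc(CO)cc1OC | starting material
2 | but-3-en-2-yl acetate (racemic) | CC(OC(C)=O)C=C | starting material
3 | (1R,2R)-1-(3,4-dimethoxyphenyl)-2-methylbut-3-en-1-ol | O[C@@H](c1ccc(OC)c(OC)c1)[C@@H](C=C)C | intermediate
4 | 4-[(1R,2R)-1-{[(E)-1,2-dichloroethenyl]oxy}-2-methylbut-3-en-1-yl]-1,2-dimethoxybenzene | Cl/C=C(/Cl)O[C@@H](c1ccc(OC)c(OC)c1)[C@@H](C=C)C | intermediate
5 | lithium 2-{[(1R,2R)-1-(3,4-dimethoxyphenyl)-2-methylbut-3-en-1-yl]oxy}ethyn-1-ide | [Li]C#CO[C@@H](c1ccc(OC)c(OC)c1)[C@@H](C=C)C | intermediate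
6 | triisopropyl[({(1R,2R)-1-(3,4-dimethoxyphenyl)-2-methylbut-3-en-1-yl}oxy)ethynyl]silane | CC(C)[Si](C#CO[C@@H](c1ccc(OC)c(OC)c1)[C@@H](C=C)C)(C(C)C)C(C)C | intermediate
7 | 9-[(3R,4R)-4-(3,4-dimethoxyphenyl)-3-methyl-4-{[(triisopropylsilyl)ethynyl]oxy}butyl]-9-borabicyclo[3.3.1]nonane | CC(C)[Si](C#CO[C@@H](c1ccc(OC)c(OC)c1)[C@@H](CCB1C2CCCC1CCC2)C)(C(C)C)C(C)C | intermediate
8 | (3R,4R)-4-(3,4-dimethoxyphenyl)-3-methyl-4-{[(triisopropylsilyl)ethynyl]oxy}butan-1-ol | CC(C)[Si](C#CO[C@@H](c1ccc(OC)c(OC)c1)[C@@H](CCO)C)(C(C)C)C(C)C | intermediate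
9 | (3R,4R)-4-(3,4-dimethoxyphenyl)-3-methyl-4-{[(triisopropylsilyl)ethynyl]oxy}butanal | CC(C)[Si](C#CO[C@@H](c1ccc(OC)c(OC)c1)[C@@H](CC=O)C)(C(C)C)C(C)C | intermediate
10 | pent-1-en-4-yne | C=CCC#C | starting material
11 | lithium pent-4-en-1-yn-1-ide | [Li]C#CCC=C | intermediate
12 | (8R,9R)-9-(3,4-dimethoxyphenyl)-8-methyl-9-{[(triisopropylsilyl)ethynyl]oxy}non-1-en-4-yn-6-ol (C6 not defined) | CC(C)[Si](C#CO[C@@H](c1ccc(OC)c(OC)c1)[C@@H](CC(O)C#CCC=C)C)(C(C)C)C(C)C | intermediate
13 | (8R,9R)-9-(3,4-dimethoxyphenyl)-8-methyl-9-{[(triisopropylsilyl)ethynyl]oxy}non-1-en-4-yn-6-one | CC(C)[Si](C#CO[C@@H](c1ccc(OC)c(OC)c1)[C@@H](CC(=O)C#CCC=C)C)(C(C)C)C(C)C | intermediate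
14 | (4E,8R,9R)-9-(3,4-dimethoxyphenyl)-4-methoxy-8-methyl-9-{[(triisopropylsilyl)ethynyl]oxy}nona-1,4-dien-6-one | CC(C)[Si](C#CO[C@@H](c1ccc(OC)c(OC)c1)[C@@H](CC(=O)/C=C(/OC)CC=C)C)(C(C)C)C(C)C | intermediate
15 | (4E,8R,9R)-9-(3,4-dimethoxyphenyl)-4-methoxy-8-methyl-7-(trifluoroacetyl)-9-{[(triisopropylsilyl)ethynyl]oxy}nona-1,4-dien-6-one (C7 not defined) | CC(C)[Si](C#CO[C@@H](c1ccc(OC)c(OC)c1)[C@@H](C(C(=O)C(F)(F)F)C(=O)/C=C(/OC)CC=C)C)(C(C)C)C(C)C | intermediate
16 | (4E,8R,9R)-7-diazo-9-(3,4-dimethoxyphenyl)-4-methoxy-8-methyl-9-{[(triisopropylsilyl)ethynyl]oxy}nona-1,4-dien-6-one | CC(C)[Si](C#CO[C@@H](c1ccc(OC)c(OC)c1)[C@@H](C(=[N+]=[N-])C(=O)/C=C(/OC)CC=C)C)(C(C)C)C(C)C | intermediate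
17 | (4E,8R,9R)-7-diazo-9-(3,4-dimethoxyphenyl)-9-(ethynyloxy)-4-methoxy-8-methylnona-1,4-dien-6-one | C#CO[C@@H](c1ccc(OC)c(OC)c1)[C@@H](C(=[N+]=[N-])C(=O)/C=C(/OC)CC=C)C | intermediate
18 | (3E)-2-[(1R,2R)-1-(3,4-dimethoxyphenyl)-1-(ethynyloxy)propan-2-yl]-4-methoxyhepta-1,3,6-trien-1-one (vinylketene) | C#CO[C@@H](c1ccc(OC)c(OC)c1)[C@@H](C(=C=O)/C=C(/OC)CC=C)C | intermediate
19 | (3R,4R)-3-(3,4-dimethoxyphenyl)-5-[(1E)-2-methoxypenta-1,4-dien-1-yl]-4-methyl-2-oxabicyclo[3.2.0]hept-1(7)-en-6-one (C5 not defined) | O=C1C=C2O[C@@H](c3ccc(OC)c(OC)c3)[C@H](C)C12/C=C(/OC)CC=C | intermediate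
20 | 2-[(4R,5R)-5-(3,4-dimethoxyphenyl)-3-[(1E)-2-methoxypenta-1,4-dien-1-yl]-4-methyl-4,5-dihydrofuran-2-yl]ethen-1-one (dienylketene) | O=C=CC1=C(/C=C(/OC)CC=C)[C@@H](C)[C@H](c2ccc(OC)c(OC)c2)O1 | intermediate
21 | (2R,3R,5S)-2-(3,4-dimethoxyphenyl)-5-methoxy-3-methyl-5-(prop-2-en-1-yl)-2,3-dihydro-1-benzofuran-6(5H)-one | C=CC[C@]1(OC)C=C2C(=CC1=O)O[C@@H](c1ccc(OC)c(OC)c1)[C@@H]2C | target

Total step count: 10. Longest linear sequence: 10 steps (1 to 21).

**Three steps most likely to fail**

1. Step 10 (Proposed new method).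
 - What may go wrong: the photogenerated species may undergo 1,2-hydrogen shift from C3 instead of Wolff rearrangement. The vinylketene may be taken by the allyl alkene or by traces of water instead of the ynol ether. The 6π closure may show poor facial selectivity at C5. Because the product itself ring-opens on irradiation to dienylketene 20 and recloses in the dark, the unwanted C5 epimer can be resubmitted to irradiation.
 - Fallback (known chemistry; sets out from 3, comes back at 21): the two ring closures are separated. Alcohol 3 is silylated (t-BuMe2SiCl, imidazole) to the silyl ether F1. F1 is taken through the operations of steps 3 to 8: 9-BBN then NaOH/H2O2 to the primary alcohol F2, SO3·pyridine/DMSO to the aldehyde F3, addition of 11 to the propargylic alcohol F4, MnO2 to the ynone F5, K2CO3/MeOH to the β-methoxy enone F6, and trifluoroacetylation/MsN3 diazo transfer to the diazo ketone F7. Irradiation of F7 with commercial ethoxyacetylene (bimolecular photochemical Danheiser annulation: Wolff rearrangement, [2+2], 4π opening, 6π closure) should give the 3-ethoxycyclohexa-2,4-dienone F8 after separation of its C6 epimer. Bu4NF releases the alcohol F9. F9 closes the dihydrofuran by acid-catalysed (pyridinium p-toluenesulfonate) intramolecular addition–elimination at the ethoxy-bearing vinylogous ester carbon with loss of ethanol, giving 21.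

2. Step 8.
 - What may go wrong: enolisation at the doubly allylic γ-CH2 instead of the α′-CH2, leading to misplaced acylation or migration of the skipped alkene into conjugation.
 - Fallback (sets out from 14, comes back at 16): the enolate is avoided. 14 is condensed with tert-butoxybis(dimethylamino)methane (toluene, 50 °C) to the α′-(dimethylaminomethylene) ketone F10. Diazo transfer from MsN3 to this enaminone, with loss of the sulfonylformamidine, should give 16.

3. Step 2.
 - What may go wrong: elimination or Wittig-type rearrangement at the electron-rich benzylic C–O centre under KH and n-BuLi, or sigmatropic loss of the benzylic ynol ether if the mixture warms.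
 - Fallback (sets out from 3, comes back at 6 through 5): 3 is converted into the formate F11 (HCO2H/Ac2O, pyridine). Ramirez dibromo-olefination of the formyl group (CBr4, PPh3) gives the 2,2-dibromovinyl ether F12. n-BuLi (2.2 equiv, −78 °C) converts F12 by elimination and Br–Li exchange into 5, which is silylated as in step 2 to give 6.

**Further compounds**

F1 | step 10 | tert-butyl{[(1R,2R)-1-(3,4-dimethoxyphenyl)-2-methylbut-3-en-1-yl]oxy}dimethylsilane | CC(C)(C)[Si](C)(C)O[C@@H](c1ccc(OC)c(OC)c1)[C@@H](C=C)C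
F2 | step 10 | (3R,4R)-4-[(tert-butyldimethylsilyl)oxy]-4-(3,4-dimethoxyphenyl)-3-methylbutan-1-ol | CC(C)(C)[Si](C)(C)O[C@@H](c1ccc(OC)c(OC)c1)[C@@H](CCO)C
F3 | step 10 | (3R,4R)-4-[(tert-butyldimethylsilyl)oxy]-4-(3,4-dimethoxyphenyl)-3-methylbutanal | CC(C)(C)[Si](C)(C)O[C@@H](c1ccc(OC)c(OC)c1)[C@@H](CC=O)C
F4 | step 10 | (8R,9R)-9-[(tert-butyldimethylsilyl)oxy]-9-(3,4-dimethoxyphenyl)-8-methylnon-1-en-4-yn-6-ol (C6 not defined) | CC(C)(C)[Si](C)(C)O[C@@H](c1ccc(OC)c(OC)c1)[C@@H](CC(O)C#CCC=C)C
F5 | step 10 | (8R,9R)-9-[(tert-butyldimethylsilyl)oxy]-9-(3,4-dimethoxyphenyl)-8-methylnon-1-en-4-yn-6-one | CC(C)(C)[Si](C)(C)O[C@@H](c1ccc(OC)c(OC)c1)[C@@H](CC(=O)C#CCC=C)C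
F6 | step 10 | (4E,8R,9R)-9-[(tert-butyldimethylsilyl)oxy]-9-(3,4-dimethoxyphenyl)-4-methoxy-8-methylnona-1,4-dien-6-one | CC(C)(C)[Si](C)(C)O[C@@H](c1ccc(OC)c(OC)c1)[C@@H](CC(=O)/C=C(/OC)CC=C)C
F7 | step 10 | (4E,8R,9R)-9-[(tert-butyldimethylsilyl)oxy]-7-diazo-9-(3,4-dimethoxyphenyl)-4-methoxy-8-methylnona-1,4-dien-6-one | CC(C)(C)[Si](C)(C)O[C@@H](c1ccc(OC)c(OC)c1)[C@@H](C(=[N+]=[N-])C(=O)/C=C(/OC)CC=C)C
F8 | step 10 | (6S)-4-[(1R,2R)-1-[(tert-butyldimethylsilyl)oxy]-1-(3,4-dimethoxyphenyl)propan-2-yl]-3-ethoxy-6-methoxy-6-(prop-2-en-1-yl)cyclohexa-2,4-dien-1-one | C=CC[C@]1(OC)C=C([C@@H](C)[C@@H](O[Si](C)(C)C(C)(C)C)c2ccc(OC)c(OC)c2)C(OCC)=CC1=O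
F9 | step 10 | (6S)-4-[(1R,2R)-1-(3,4-dimethoxyphenyl)-1-hydroxypropan-2-yl]-3-ethoxy-6-methoxy-6-(prop-2-en-1-yl)cyclohexa-2,4-dien-1-one | C=CC[C@]1(OC)C=C([C@@H](C)[C@@H](O)c2ccc(OC)c(OC)c2)C(OCC)=CC1=O
F10 | step 8 | (4E,8R,9R)-9-(3,4-dimethoxyphenyl)-7-[(dimethylamino)methylidene]-4-methoxy-8-methyl-9-{[(triisopropylsilyl)ethynyl]oxy}nona-1,4-dien-6-one | CC(C)[Si](C#CO[C@@H](c1ccc(OC)c(OC)c1)[C@@H](C(=CN(C)C)C(=O)/C=C(/OC)CC=C)C)(C(C)C)C(C)C
F11 | step 2 | (1R,2R)-1-(3,4-dimethoxyphenyl)-2-methylbut-3-en-1-yl formate | O=CO[C@@H](c1ccc(OC)c(OC)c1)[C@@H](C=C)C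
F12 | step 2 | 4-[(1R,2R)-1-[(2,2-dibromoethenyl)oxy]-2-methylbut-3-en-1-yl]-1,2-dimethoxybenzene | BrC(Br)=CO[C@@H](c1ccc(OC)c(OC)c1)[C@@H](C=C)C
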